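A direct plan would join ring A and ring B through an acetal first and form ring C last.
Directed ortho-lithiation (n-BuLi) and acylation would give the 2,6-bis(methoxymethoxy)aryl silyloxymethyl ketone A1, and [Ir(OMe)(cod)]2-catalysed C–H borylation followed by oxidation with NaBO3 would add the third ring-A oxygen to give phenol A2.
Acid would then strip the protecting groups and tie the ketone to the silyl-protected 4-hydroxybenzaldehyde A3, itself made by bromine–lithium exchange and formylation, as the seven-membered benzylidene acetal A4, whose free 8-OH would be prenylated to the ether A5.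
A chiral phosphoric acid would finally shift the acetal carbon from oxygen to the α-carbon of the ketone and so contract the acetal ring to ring C in the silyl-protected dihydroflavonol A6, from which KHF2 would free the target.
Weakest would be this ring contraction: an untested rearrangement would have to make the C2–C3 bond, ring C and both stereocentres at once, on the most precious intermediate, through a benzylic cation beside an acid-labile prenyl ether.
Second would be the closure of the seven-membered mixed phenol–alcohol acetal on an unprotected acylphloroglucinol: nothing would steer it against oligomeric acetals, and the ring would stay acid-labile afterwards.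
Third would be the lithiation, borylation–oxidation and formylation steps: they would spend a third of the route re-creating a phloroglucinol oxygen pattern and a protected 4-hydroxybenzaldehyde that can be bought.

**Plan of the new route**
The retrosynthesis cuts C3–O (enol oxidation of a flavanone, the laboratory copy of flavanone 3-hydroxylase), then the C2–C1′ bond between ring C and ring B, then the prenyl ether, and last O1–C2 and C2–C3, which returns C2 to a one-carbon reagent and the rest to 2′,4′,6′-trihydroxyacetophenone.
Forward, ring A is bought, ring C is fused to it at once as a flat, achiral 4-pyranone (a chromone), and ring B is attached last as an intact aryl group; no seven-membered ring occurs.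
The feature that allows this: C2 of the target is O1-bound, benzylic and β to the C4 carbonyl, so ring C is a saturated chromone whose C2=C3 bond is an enone acceptor for an aryl–metal species, and C3 is the α-carbon of that ketone, trans to the C2 aryl group.
The catalyst sets C2, and C2 sets C3 by shielding one face of the enol ether; no untested rearrangement and no medium-ring acetal are needed.
All three ring-A oxygens come with the starting material, the prenyl ether is made on a cheap achiral chromone, and only the last two steps handle chiral material, both near neutrality.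

Key step: step 3

Remark: flavonoid numbering (O1, C2, C3, C4, C4a, C5–C8, C8a; ring B C1′–C6′) is used for all chromone, flavanone and dihydroflavonol compounds.
Assumption: the (S)-enantiomer of the diphosphine is taken to deliver the aryl group to the Re face of C2; should a trial with phenylboronic acid show the opposite sense, the (R)-ligand is used and nothing else changes.

Step 1
Reactants: 1 1-(2,4,6-trihydroxyphenyl)ethan-1-one (2′,4′,6′-trihydroxyacetophenone)
Product: 3 5,7-dihydroxy-4H-chromen-4-one, via enaminone 2 (not isolated)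
Conditions: Me2NCH(OMe)2 (3 equiv), DMF, 60 °C, 4 h; evaporate; 2 M aq HCl–MeOH 1:4, 60 °C, 1 h
Reagents that add atoms: N,N-dimethylformamide dimethyl acetal, COC(OC)N(C)C (the C2–H carbon of 3; its dimethylamino group stays only in 2)
Why: Enaminone formation at the acetyl methyl group with the formamide acetal, followed by acid-promoted addition–elimination of the ortho phenol with loss of dimethylamine, is the standard chromone synthesis from 2-hydroxyacetophenones; the two ortho phenols are equivalent, so only one chromone can form, and no stereocentre is made.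

Step 2
Reactants: 3 5,7-dihydroxy-4H-chromen-4-one; 4 1-bromo-3-methylbut-2-ene (prenyl bromide)
Product: 5 5-hydroxy-7-[(3-methylbut-2-en-1-yl)oxy]-4H-chromen-4-one
Conditions: K2CO3 (1.1 equiv), 4 (1.05 equiv), acetone, 45 °C, 6 h
Reagents that add atoms: none
Why: Williamson ether synthesis under chelation control, in which the 5-OH is held in a hydrogen bond to the C4 carbonyl so that the carbonate deprotonates only the more acidic 7-OH (a vinylogous carboxylic acid), here on a cheap achiral chromone; no stereocentre.

Step 3
Reactants: 5 5-hydroxy-7-[(3-methylbut-2-en-1-yl)oxy]-4H-chromen-4-one; 6 {4-[(tert-butyldimethylsilyl)oxy]phenyl}boronic acid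
Product: 8 (2S)-5-hydroxy-2-(4-hydroxyphenyl)-7-[(3-methylbut-2-en-1-yl)oxy]-2,3-dihydro-4H-chromen-4-one [(S)-7-O-prenylnaringenin], via silyl ether 7 (not isolated)
Conditions: [Rh(OH)(cod)]2 (1.5 mol %), (S)-2,2′-bis[bis(3,4,5-trifluorophenyl)phosphino]-6,6′-dimethoxy-1,1′-biphenyl (3.3 mol %), 6 (2.5 equiv), toluene–H2O 10:1, 40 °C, 12 h; silica plug, concentrate; KHF2 (2 equiv), MeOH, rt, 2 h
Reagents that add atoms: none
Why: Hayashi–Miyaura reaction (rhodium-catalysed asymmetric 1,4-addition of an arylboronic acid to an enone), with close precedent for chromones as acceptors giving flavanones: the aryl group passes from boron to the hydroxo complex of monovalent rhodium, the C2=C3 bond of 5 inserts into the aryl–rhodium bond with the aryl group going to C2, and water cleaves the resulting oxa-π-allyl rhodium enolate at C3 and returns the hydroxo complex. The step makes the C2–C1′ bond and closes no ring; ring B is attached intact to the preformed rings A and C. The only new stereocentre, C2, is set by the diphosphine, which lets the aryl group reach the Re face of C2 (the face on which O1, C3 and H run clockwise) and so gives the 2S flavanone, the arrangement that is called 2R once C3 carries oxygen. The selectivities needed are 1,4- over 1,2-addition, which the vinylogous ester secures, and insertion of the enone in preference to the prenyl double bond, which is trisubstituted and unactivated; the hydrogen bond from 5-OH to the C4 carbonyl offsets the donor effect of the two ring-A oxygens on C2. The electron-poor phosphine should speed insertion enough for 40 °C without added base, so the product is not opened to the chalcone that would racemise C2. Potassium hydrogen difluoride then removes the aryl silyl ether, which served only to keep the boronic acid from protodeboronation, under non-basic conditions.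

Step 4
Reactants: 8 (2S)-5-hydroxy-2-(4-hydroxyphenyl)-7-[(3-methylbut-2-en-1-yl)oxy]-2,3-dihydro-4H-chromen-4-one
Product: 11 (2R,3R)-3,5-dihydroxy-2-(4-hydroxyphenyl)-7-[(3-methylbut-2-en-1-yl)oxy]-2,3-dihydro-4H-chromen-4-one (7-prenyloxyaromadendrin), via silyl enol ether 9 (not isolated), via silyloxy epoxide 10 (not isolated)
Conditions: Me3SiOTf (4 equiv), Et3N (6 equiv), CH2Cl2, −20 → 0 °C, 1 h, dark; pentane, cold aq NaHCO3 wash, concentrate; dimethyldioxirane (1.05 equiv, ca. 0.07 M in acetone), CH2Cl2, −78 °C, 30 min; concentrate cold; citric acid (0.3 equiv), MeOH, 0 °C → rt, 30 min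
Reagents that add atoms: dimethyldioxirane, CC1(C)OO1 (oxygen of the 3-OH); trimethylsilyl trifluoromethanesulfonate, C[Si](C)(C)OS(=O)(=O)C(F)(F)F (silyl groups of 9 and 10 only)
Why: Rubottom oxidation, the laboratory counterpart of flavanone 3-hydroxylase: soft enolisation silylates both phenols and turns the ketone into the 2H-chromene silyl enol ether 9 without the strong base that would open ring C, dimethyldioxirane epoxidises the electron-rich C3=C4 enol ether bond far faster than the prenyl double bond (trisubstituted but deactivated by its allylic oxygen) and does so on the face anti to the 2-aryl group, and acid methanolysis opens the silyloxy epoxide 10 to the ketone with the C3–O bond intact and frees the phenols, so that C3 is set trans to the aryl group (3R, also the thermodynamic arrangement) while C2 is untouched and only changes its descriptor to 2R.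

## Compound list
1 | 1-(2,4,6-trihydroxyphenyl)ethan-1-one | CC(=O)c1c(O)cc(O)cc1O | starting material
2 | (2E)-3-(dimethylamino)-1-(2,4,6-trihydroxyphenyl)prop-2-en-1-one | CN(C)/C=C/C(=O)c1c(O)cc(O)cc1O | intermediate
3 | 5,7-dihydroxy-4H-chromen-4-one | O=c1ccoc2cc(O)cc(O)c12 | intermediate
4 | 1-bromo-3-methylbut-2-ene | CC(C)=CCBr | starting material
5 | 5-hydroxy-7-[(3-methylbut-2-en-1-yl)oxy]-4H-chromen-4-one | O=c1ccoc2cc(OCC=C(C)C)cc(O)c12 | intermediate
6 | {4-[(tert-butyldimethylsilyl)oxy]phenyl}boronic acid | CC(C)(C)[Si](C)(C)Oc1ccc(B(O)O)cc1 | starting material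
7 | (2S)-2-{4-[(tert-butyldimethylsilyl)oxy]phenyl}-5-hydroxy-7-[(3-methylbut-2-en-1-yl)oxy]-2,3-dihydro-4H-chromen-4-one | CC(C)=CCOc1cc(O)c2c(c1)O[C@H](c1ccc(O[Si](C)(C)C(C)(C)C)cc1)CC2=O | intermediate
8 | (2S)-5-hydroxy-2-(4-hydroxyphenyl)-7-[(3-methylbut-2-en-1-yl)oxy]-2,3-dihydro-4H-chromen-4-one | CC(C)=CCOc1cc(O)c2c(c1)O[C@H](c1ccc(O)cc1)CC2=O | intermediate
9 | (2S)-7-[(3-methylbut-2-en-1-yl)oxy]-4,5-bis[(trimethylsilyl)oxy]-2-{4-[(trimethylsilyl)oxy]phenyl}-2H-chromene | CC(C)=CCOc1cc(O[Si](C)(C)C)c2c(c1)O[C@H](c1ccc(O[Si](C)(C)C)cc1)C=C2O[Si](C)(C)C | intermediate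
10 | (2R,3R,4R)-3,4-epoxy-7-[(3-methylbut-2-en-1-yl)oxy]-4,5-bis[(trimethylsilyl)oxy]-2-{4-[(trimethylsilyl)oxy]phenyl}-3,4-dihydro-2H-chromene (oxirane oxygen anti to the 2-aryl group) | CC(C)=CCOc1cc(O[Si](C)(C)C)c2c(c1)O[C@H](c1ccc(O[Si](C)(C)C)cc1)[C@H]3O[C@@]23O[Si](C)(C)C | intermediate
11 | (2R,3R)-3,5-dihydroxy-2-(4-hydroxyphenyl)-7-[(3-methylbut-2-en-1-yl)oxy]-2,3-dihydro-4H-chromen-4-one | CC(C)=CCOc1cc(O)c2c(c1)O[C@H](c1ccc(O)cc1)[C@@H](O)C2=O | target

Total step count: 4. Longest linear sequence: 4 steps (1 → 3 → 5 → 8 → 11).

**Steps most likely to fail**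

Step 3: insertion into the donor-rich, chelated enone may be slow enough for protodeboronation of 6 to win, and any base that forms may open the flavanone to its chalcone and erode the configuration at C2. The fallback replaces catalysis by resolution. It sets out from prenyl bromide 4, which would alkylate the most acidic 7-OH of commercial racemic naringenin F1 (K2CO3 1.0 equiv, acetone, rt) to racemic 7-O-prenylnaringenin F2. Preparative chromatography on cellulose tris(3,5-dimethylphenylcarbamate) would separate F2 into 8 and its (2R)-enantiomer F3. F3 would be racemised with a trace of piperidine in ethanol through the ring-opened chalcone F4 and put through the column again. The fallback comes back to the route at 8.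

Step 4: dimethyldioxirane may epoxidise the prenyl double bond alongside the enol ether, or moisture may strip the aryl silyl ethers of 9 before the oxidant arrives. The fallback oxidises before any alkene is present and adds the prenyl group last. It sets out from chromone 3, which would be silylated at 7-OH (i-Pr3SiCl, imidazole, DMF) to 5-hydroxy-7-(triisopropylsilyloxy)chromone F5. The conditions of step 3 without the fluoride stage would add 6 to give the doubly silylated (2S)-flavanone F6. Me3SiOTf/Et3N would give the silyl enol ether F7, and an excess of dimethyldioxirane its epoxide F8. Tetrabutylammonium fluoride buffered with acetic acid (THF, 0 °C) would open the epoxide and remove all silyl groups to give (+)-aromadendrin F9. One equivalent of K2CO3 and prenyl bromide 4 in acetone would then alkylate only the 7-OH, the most acidic phenol. The fallback comes back to the route at 11.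

Step 1: the formamide acetal may O-methylate the free phenols of 1, and the condensation may stall on the triphenol. The fallback is an acid-mediated one-carbon condensation through an isolated pyrylium salt. It sets out from 1, which with triethyl orthoformate and 70 % aqueous HClO4 would give 4-ethoxy-5,7-dihydroxychromenylium perchlorate F10, filtered and kept moist. Warm water would hydrolyse F10 to 3, where the fallback comes back to the route.

Further compounds
F1 | step 3 | rac-5,7-dihydroxy-2-(4-hydroxyphenyl)-2,3-dihydro-4H-chromen-4-one (racemic naringenin) | O=C1CC(c2ccc(O)cc2)Oc2cc(O)cc(O)c12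
F2 | step 3 | rac-5-hydroxy-2-(4-hydroxyphenyl)-7-[(3-methylbut-2-en-1-yl)oxy]-2,3-dihydro-4H-chromen-4-one | CC(C)=CCOc1cc(O)c2c(c1)OC(c1ccc(O)cc1)CC2=O
F3 | step 3 | (2R)-5-hydroxy-2-(4-hydroxyphenyl)-7-[(3-methylbut-2-en-1-yl)oxy]-2,3-dihydro-4H-chromen-4-one | CC(C)=CCOc1cc(O)c2c(c1)O[C@@H](c1ccc(O)cc1)CC2=O
F4 | step 3 | (2E)-1-{2,6-dihydroxy-4-[(3-methylbut-2-en-1-yl)oxy]phenyl}-3-(4-hydroxyphenyl)prop-2-en-1-one | CC(C)=CCOc1cc(O)c(C(=O)/C=C/c2ccc(O)cc2)c(O)c1
F5 | step 4 | 5-hydroxy-7-{[tri(propan-2-yl)silyl]oxy}-4H-chromen-4-one | O=c1ccoc2cc(O[Si](C(C)C)(C(C)C)C(C)C)cc(O)c12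
F6 | step 4 | (2S)-2-{4-[(tert-butyldimethylsilyl)oxy]phenyl}-5-hydroxy-7-{[tri(propan-2-yl)silyl]oxy}-2,3-dihydro-4H-chromen-4-one | CC(C)[Si](Oc1cc(O)c2c(c1)O[C@H](c1ccc(O[Si](C)(C)C(C)(C)C)cc1)CC2=O)(C(C)C)C(C)C
F7 | step 4 | (2S)-2-{4-[(tert-butyldimethylsilyl)oxy]phenyl}-7-{[tri(propan-2-yl)silyl]oxy}-4,5-bis[(trimethylsilyl)oxy]-2H-chromene | CC(C)[Si](Oc1cc(O[Si](C)(C)C)c2c(c1)O[C@H](c1ccc(O[Si](C)(C)C(C)(C)C)cc1)C=C2O[Si](C)(C)C)(C(C)C)C(C)C
F8 | step 4 | (2R,3R,4R)-2-{4-[(tert-butyldimethylsilyl)oxy]phenyl}-3,4-epoxy-7-{[tri(propan-2-yl)silyl]oxy}-4,5-bis[(trimethylsilyl)oxy]-3,4-dihydro-2H-chromene | CC(C)[Si](Oc1cc(O[Si](C)(C)C)c2c(c1)O[C@H](c1ccc(O[Si](C)(C)C(C)(C)C)cc1)[C@H]3O[C@@]23O[Si](C)(C)C)(C(C)C)C(C)C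
F9 | step 4 | (2R,3R)-3,5,7-trihydroxy-2-(4-hydroxyphenyl)-2,3-dihydro-4H-chromen-4-one ((+)-aromadendrin) | Oc1cc(O)c2c(c1)O[C@H](c1ccc(O)cc1)[C@@H](O)C2=O
F10 | step 1 | 4-ethoxy-5,7-dihydroxychromenylium perchlorate | CCOc1cc[o+]c2cc(O)cc(O)c12.[O-]Cl(=O)(=O)=O
A1 | direct plan | 1-[2,6-bis(methoxymethoxy)phenyl]-2-[(tert-butyldimethylsilyl)oxy]ethan-1-one | COCOc1cccc(OCOC)c1C(=O)CO[Si](C)(C)C(C)(C)C
A2 | direct plan | 2-[(tert-butyldimethylsilyl)oxy]-1-[4-hydroxy-2,6-bis(methoxymethoxy)phenyl]ethan-1-one | COCOc1cc(O)cc(OCOC)c1C(=O)CO[Si](C)(C)C(C)(C)C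
A3 | direct plan | 4-[(tert-butyldimethylsilyl)oxy]benzaldehyde | O=Cc1ccc(O[Si](C)(C)C(C)(C)C)cc1
A4 | direct plan | rac-2-{4-[(tert-butyldimethylsilyl)oxy]phenyl}-6,8-dihydroxy-2H-1,3-benzodioxepin-5(4H)-one | Oc1cc(O)c2C(=O)COC(c3ccc(O[Si](C)(C)C(C)(C)C)cc3)Oc2c1
A5 | direct plan | rac-2-{4-[(tert-butyldimethylsilyl)oxy]phenyl}-6-hydroxy-8-[(3-methylbut-2-en-1-yl)oxy]-2H-1,3-benzodioxepin-5(4H)-one | CC(C)=CCOc1cc(O)c2C(=O)COC(c3ccc(O[Si](C)(C)C(C)(C)C)cc3)Oc2c1
A6 | direct plan | (2R,3R)-2-{4-[(tert-butyldimethylsilyl)oxy]phenyl}-3,5-dihydroxy-7-[(3-methylbut-2-en-1-yl)oxy]-2,3-dihydro-4H-chromen-4-one | CC(C)=CCOc1cc(O)c2c(c1)O[C@H](c1ccc(O[Si](C)(C)C(C)(C)C)cc1)[C@@H](O)C2=O
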